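**Retrosynthetic overview**
1. Target 17 ← aldehyde 13 plus tetradecylmagnesium bromide (side-chain C2′–C3′ bond); the aldehyde comes from the silyl-protected two-carbon arm on ring C2.
2. Ring C3 methylene ← the C3 ketone of oxolan-3-one 8, removed by reduction and radical deoxygenation.
3. Oxolan-3-one 8 ← 5-methylidene-1,3-dioxolane 6 by a Lewis-acid O→C 1,3-shift that makes the C4–C5 bond. The dioxolane ring is formed first (step 1) and the oxolane ring second (step 5).
4. 6 ← L-malic acid + pentanal (cis-dioxolanone), then side-chain acid reduction, silylation and carbonyl methylenation.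
5. Feature: in the oxolane ring O1–C2–C3–C4–C5, O1 and C2 (with its two-carbon arm) are the hydroxyl oxygen and carbinol carbon of L-malic acid, and C5 (with butyl) is the carbonyl carbon of pentanal. The C4–C5 ring bond can therefore be made by trading an acetal C–O bond for a C–C bond.

Key step: step 5

Assumption: centres that are erased later are not upgraded to single epimers: C3 of 9 and 10 (drawn as the expected 3S epimer) and the carbinol carbon of 16 (both epimers). The acetal carbon of 3–6 is drawn as the expected major cis epimer, with any trans epimer removed by chromatography at 5.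

**Route**

Step 1
Reactants: 1 L-malic acid; 2 pentanal
Product: 3 2-[(2S,4S)-2-butyl-5-oxo-1,3-dioxolan-4-yl]acetic acid
Conditions: pentanal (1.5 equiv), p-TsOH·H2O (cat.), pentane, reflux, Dean–Stark
Reagents that add atoms: none
Why: Acid-catalysed acetalization of the α-hydroxy acid unit (Seebach-type dioxolanone formation) should be preferred over the six-membered acetal through the β-carboxyl, and under equilibrating conditions the butyl group should settle cis to the CH2CO2H arm, the malic stereocentre not being touched.

Step 2
Reactants: 3 2-[(2S,4S)-2-butyl-5-oxo-1,3-dioxolan-4-yl]acetic acid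
Product: 4 (2S,5S)-2-butyl-5-(2-hydroxyethyl)-1,3-dioxolan-4-one
Conditions: BH3·SMe2, THF, 0 °C → rt; then H2O (pH 7 buffer), 0 °C
Reagents that add atoms: none
Why: Chemoselective borane reduction: the free acid is reduced through its acyloxyborane much faster than the ester-type carbonyl of the dioxolanone, no stereocentre is involved, and the alcohol is silylated at once to forestall translactonization.

Step 3
Reactants: 4 (2S,5S)-2-butyl-5-(2-hydroxyethyl)-1,3-dioxolan-4-one
Product: 5 (2S,5S)-2-butyl-5-[2-(tert-butyldimethylsilyloxy)ethyl]-1,3-dioxolan-4-one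
Conditions: TBSCl, imidazole, CH2Cl2, 0 °C → rt
Reagents that add atoms: tert-butyldimethylsilyl chloride, CC(C)(C)[Si](C)(C)Cl
Why: Imidazole-promoted silylation of a primary alcohol (Corey silyl ether formation) is too mild to open the dioxolanone.

Step 4
Reactants: 5 (2S,5S)-2-butyl-5-[2-(tert-butyldimethylsilyloxy)ethyl]-1,3-dioxolan-4-one
Product: 6 (2S,4S)-2-butyl-4-[2-(tert-butyldimethylsilyloxy)ethyl]-5-methylidene-1,3-dioxolane
Conditions: Cp2TiMe2 (2.5 equiv), toluene, 65 °C, dark; filtration through Et3N-deactivated basic alumina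
Reagents that add atoms: dimethyltitanocene Cp2TiMe2, C[Ti](C)(C1C=CC=C1)C1C=CC=C1
Why: Petasis methylenation: Cp2TiMe2 loses methane on heating to give Cp2Ti=CH2, which converts the ester-type carbonyl into the exocyclic enol ether through an oxatitanacyclobutane without acid or base, so the adjacent C4 centre and the silyl ether are left alone.

Step 5
Reactants: 6 (2S,4S)-2-butyl-4-[2-(tert-butyldimethylsilyloxy)ethyl]-5-methylidene-1,3-dioxolane
Product: 8 (2S,5R)-5-butyl-2-[2-(tert-butyldimethylsilyloxy)ethyl]oxolan-3-one, via oxocarbenium aluminium-enolate zwitterion 7 (not isolated)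
Conditions: Me2AlCl (1.5 equiv), CH2Cl2, −78 °C → 0 °C; then sat. aq. NaHCO3
Reagents that add atoms: none
Why: Me2AlCl binds the enol-ether oxygen O1 of 6 and breaks the O1–C2 acetal bond, giving zwitterion 7, in which a chlorodimethylaluminium enolate and a butyl-substituted oxocarbenium ion stay joined through the malic carbon; the enolate CH2 then adds to the oxocarbenium carbon and forms the C4–C5 bond of the oxolan-3-one. The closest known reaction type is the Petasis–Ferrier rearrangement of methylidene-1,3-dioxolanes and -dioxanes promoted by alkylaluminium Lewis acids. The ring closes in a 5-(enolendo)-endo-trig aldol-type mode, formally disfavoured but accepted in this reaction class because both reactive ends are generated as a contact ion pair held by a three-atom tether. The C2 centre comes unchanged from L-malic acid and controls the new C5 centre: the (E)-oxocarbenium ion should be attacked through an envelope in which the butyl group and the C2 silyloxyethyl arm are both pseudo-equatorial, which places them cis. The step needs 2,5-cis selectivity and arrest at the ketone; the first is secured by the resident C2 substituent (and by the cis acetal of 6 if the ion pair collapses with retention), the second by Me2AlCl, which has no β-hydrogen to reduce the ketone and transfers methyl only slowly at −78 °C.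

Step 6
Reactants: 8 (2S,5R)-5-butyl-2-[2-(tert-butyldimethylsilyloxy)ethyl]oxolan-3-one
Product: 9 (2S,3S,5R)-5-butyl-2-[2-(tert-butyldimethylsilyloxy)ethyl]oxolan-3-ol
Conditions: NaBH4, MeOH, −20 °C
Reagents that add atoms: none
Why: Borohydride reduction of the ketone, with hydride expected to approach anti to the C2 arm to give mainly the all-cis 3S alcohol; either epimer serves because step 8 removes this centre, and prompt reduction takes away the enolizable α-alkoxy ketone before C2 can epimerize.

Step 7
Reactants: 9 (2S,3S,5R)-5-butyl-2-[2-(tert-butyldimethylsilyloxy)ethyl]oxolan-3-ol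
Product: 10 O-{(2S,3S,5R)-5-butyl-2-[2-(tert-butyldimethylsilyloxy)ethyl]oxolan-3-yl} 1H-imidazole-1-carbothioate
Conditions: 1,1′-thiocarbonyldiimidazole, DMAP (cat.), toluene, 80 °C
Reagents that add atoms: 1,1′-thiocarbonyldiimidazole, S=C(n1ccnc1)n1ccnc1
Why: Thioacylation of the secondary alcohol under neutral conditions that spare the silyl ether gives the thiocarbonyl derivative needed for the first stage of a Barton–McCombie deoxygenation.

Step 8
Reactants: 10 O-{(2S,3S,5R)-5-butyl-2-[2-(tert-butyldimethylsilyloxy)ethyl]oxolan-3-yl} 1H-imidazole-1-carbothioate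
Product: 11 tert-butyl{2-[(2R,5R)-5-butyloxolan-2-yl]ethoxy}dimethylsilane
Conditions: Bu3SnH, AIBN (cat.), toluene, 110 °C
Reagents that add atoms: none
Why: Barton–McCombie deoxygenation: the tributyltin radical adds to the thiocarbonyl sulfur, the C3–O bond fragments to a secondary ring radical, and Bu3SnH delivers hydrogen, so C3 becomes CH2 without touching C2 or C5.

Step 9
Reactants: 11 tert-butyl{2-[(2R,5R)-5-butyloxolan-2-yl]ethoxy}dimethylsilane
Product: 12 2-[(2R,5R)-5-butyloxolan-2-yl]ethan-1-ol
Conditions: Bu4NF, THF, 0 °C → rt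
Reagents that add atoms: none
Why: Fluoride cleavage of the primary silyl ether (desilylation), to which the dialkyl oxolane is inert.

Step 10
Reactants: 12 2-[(2R,5R)-5-butyloxolan-2-yl]ethan-1-ol
Product: 13 2-[(2R,5R)-5-butyloxolan-2-yl]acetaldehyde
Conditions: Dess–Martin periodinane, CH2Cl2, 0 °C → rt
Reagents that add atoms: none
Why: Dess–Martin oxidation stops at the aldehyde under near-neutral conditions, which matters because the β-alkoxy aldehyde could open by retro-oxa-Michael elimination under base; the aldehyde is used directly.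

Step 11
Reactants: 13 2-[(2R,5R)-5-butyloxolan-2-yl]acetaldehyde; 14 1-bromotetradecane
Product: 16 1-[(2R,5R)-5-butyloxolan-2-yl]hexadecan-2-ol, via tetradecylmagnesium bromide 15 (not isolated)
Conditions: Mg, I2 (cat.), THF, reflux; then 13, THF, −78 °C → 0 °C; then H2O
Reagents that add atoms: none
Why: Grignard formation from the primary bromide and 1,2-addition to the aldehyde at low temperature builds the C2′–C3′ bond of the side chain; the carbinol forms as both epimers, which is immaterial because step 12 oxidises it.

Step 12
Reactants: 16 1-[(2R,5R)-5-butyloxolan-2-yl]hexadecan-2-ol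
Product: 17 1-[(2R,5R)-5-butyloxolan-2-yl]hexadecan-2-one
Conditions: Dess–Martin periodinane, CH2Cl2, rt
Reagents that add atoms: none
Why: Dess–Martin oxidation of the secondary alcohol gives the ketone under non-basic conditions, so the β-alkoxy ketone is not exposed to retro-oxa-Michael epimerization at ring C2.

**Compound list**
1 | L-malic acid, (2S)-2-hydroxybutanedioic acid | O[C@@H](CC(=O)O)C(=O)O | starting material
2 | pentanal | CCCCC=O | starting material
3 | 2-[(2S,4S)-2-butyl-5-oxo-1,3-dioxolan-4-yl]acetic acid | OC(=O)C[C@H]1C(=O)O[C@@H](CCCC)O1 | intermediate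
4 | (2S,5S)-2-butyl-5-(2-hydroxyethyl)-1,3-dioxolan-4-one | OCC[C@H]1C(=O)O[C@@H](CCCC)O1 | intermediate
5 | (2S,5S)-2-butyl-5-[2-(tert-butyldimethylsilyloxy)ethyl]-1,3-dioxolan-4-one | CC(C)(C)[Si](C)(C)OCC[C@H]1C(=O)O[C@@H](CCCC)O1 | intermediate
6 | (2S,4S)-2-butyl-4-[2-(tert-butyldimethylsilyloxy)ethyl]-5-methylidene-1,3-dioxolane | CC(C)(C)[Si](C)(C)OCC[C@H]1C(=C)O[C@@H](CCCC)O1 | intermediate
7 | oxocarbenium aluminium-enolate zwitterion: O-pentylidene oxocarbenium ion on the (S)-carbinol carbon bearing the chlorodimethylaluminate enolate of the methyl ketone | CCCCC=[O+][C@@H](CCO[Si](C)(C)C(C)(C)C)C(=C)O[Al-](C)(C)Cl | intermediate (not isolated)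
8 | (2S,5R)-5-butyl-2-[2-(tert-butyldimethylsilyloxy)ethyl]oxolan-3-one | CC(C)(C)[Si](C)(C)OCC[C@H]1C(=O)C[C@@H](CCCC)O1 | intermediate
9 | (2S,3S,5R)-5-butyl-2-[2-(tert-butyldimethylsilyloxy)ethyl]oxolan-3-ol | CC(C)(C)[Si](C)(C)OCC[C@H]1[C@@H](O)C[C@@H](CCCC)O1 | intermediate
10 | O-{(2S,3S,5R)-5-butyl-2-[2-(tert-butyldimethylsilyloxy)ethyl]oxolan-3-yl} 1H-imidazole-1-carbothioate | CC(C)(C)[Si](C)(C)OCC[C@H]1[C@@H](OC(=S)n2ccnc2)C[C@@H](CCCC)O1 | intermediate
11 | tert-butyl{2-[(2R,5R)-5-butyloxolan-2-yl]ethoxy}dimethylsilane | CC(C)(C)[Si](C)(C)OCC[C@H]1CC[C@@H](CCCC)O1 | intermediate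
12 | 2-[(2R,5R)-5-butyloxolan-2-yl]ethan-1-ol | OCC[C@H]1CC[C@@H](CCCC)O1 | intermediate
13 | 2-[(2R,5R)-5-butyloxolan-2-yl]acetaldehyde | O=CC[C@H]1CC[C@@H](CCCC)O1 | intermediate
14 | 1-bromotetradecane | CCCCCCCCCCCCCCBr | starting material
15 | tetradecylmagnesium bromide | CCCCCCCCCCCCCC[Mg]Br | intermediate (not isolated)
16 | 1-[(2R,5R)-5-butyloxolan-2-yl]hexadecan-2-ol (both carbinol epimers) | CCCCCCCCCCCCCCC(O)C[C@H]1CC[C@@H](CCCC)O1 | intermediate
17 | 1-[(2R,5R)-5-butyloxolan-2-yl]hexadecan-2-one | CCCCCCCCCCCCCCC(=O)C[C@H]1CC[C@@H](CCCC)O1 | target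

**Step count**
Total steps: 12. Longest linear sequence: 12 steps (1 → 17); 1-bromotetradecane enters in step 11.

**Steps most likely to fail, with fallbacks**

Step 5 (key rearrangement). The ion pair may recombine with poor facial selectivity at C5, or it may fragment with loss of pentanal or take up methyl from aluminium before the C–C bond forms. The fallback sets the cis relationship by hydrogenation instead; it sets out from pentanal 2 and comes back at aldehyde 13.
- Corey–Chaykovsky epoxidation of 2 (Me3SI, NaH, DMSO–THF) would give rac-2-butyloxirane F1.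
- Hydrolytic kinetic resolution with (R,R)-(salen)Co(OAc) (trivalent cobalt; salen = N,N′-bis(3,5-di-tert-butylsalicylidene)cyclohexane-1,2-diamine dianion) and 0.55 equiv of water is expected to consume the S enantiomer and leave (R)-2-butyloxirane F2.
- The dianion of methyl acetoacetate (NaH, then n-BuLi, THF, 0 °C) should open F2 at its CH2 to give methyl (6R)-6-hydroxy-3-oxodecanoate F3.
- Acid-catalysed cyclodehydration (p-TsOH cat., CH2Cl2, molecular sieves) should give methyl (2E)-2-[(5R)-5-butyloxolan-2-ylidene]acetate F4.
- Hydrogenation over Rh/Al2O3 in MeOH should deliver hydrogen to the face away from butyl and give methyl 2-[(2R,5R)-5-butyloxolan-2-yl]acetate F5.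
- iBu2AlH in CH2Cl2 at −78 °C would reduce F5 to aldehyde 13, from which steps 11 and 12 follow.

Step 1 (acetalization). The equilibrium may include the six-membered acetal through the β-carboxyl, the cis/trans ratio may stay low, and pentanal may self-condense under the acid. The fallback replaces thermodynamic Brønsted-acid dehydration by a kinetically controlled silyl-transfer acetalization; it sets out from L-malic acid 1 and comes back at acid 3.
- Per-silylation of 1 (hexamethyldisilazane, TMSCl cat.) would give bis(trimethylsilyl) (2S)-2-[(trimethylsilyl)oxy]butanedioate F6.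
- Pentanal with TMSOTf (cat.) in CH2Cl2 at −78 °C should close the five-membered ring from the silyl ether and the adjacent silyl ester, giving trimethylsilyl 2-[(2S,4S)-2-butyl-5-oxo-1,3-dioxolan-4-yl]acetate F7.
- Aqueous work-up would hydrolyse the silyl ester of F7 to 3.

Step 11 (Grignard addition). The basic organomagnesium reagent may enolize the aldehyde, the β-alkoxy aldehyde may open by retro-oxa-Michael elimination and reclose with scrambling of ring C2, and β-hydride transfer may reduce the aldehyde. The fallback avoids the aldehyde through acyl substitution; it sets out from alcohol 12 and comes back at target 17.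
- Oxidation of 12 with TEMPO (cat.) and PhI(OAc)2 in MeCN–H2O would give 2-[(2R,5R)-5-butyloxolan-2-yl]acetic acid F8.
- Coupling with N,O-dimethylhydroxylamine hydrochloride (EDC·HCl, N-methylmorpholine, CH2Cl2) would give 2-[(2R,5R)-5-butyloxolan-2-yl]-N-methoxy-N-methylacetamide F9.
- Tetradecylmagnesium bromide 15 (THF, 0 °C) should add once to F9 through the chelated tetrahedral intermediate and release ketone 17 on work-up, replacing steps 10–12.

**Further compounds**
F1 | step 5 | rac-2-butyloxirane | CCCCC1CO1
F2 | step 5 | (R)-2-butyloxirane | CCCC[C@@H]1CO1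
F3 | step 5 | methyl (6R)-6-hydroxy-3-oxodecanoate | COC(=O)CC(=O)CC[C@H](O)CCCC
F4 | step 5 | methyl (2E)-2-[(5R)-5-butyloxolan-2-ylidene]acetate | COC(=O)/C=C1\CC[C@@H](CCCC)O1
F5 | step 5 | methyl 2-[(2R,5R)-5-butyloxolan-2-yl]acetate | COC(=O)C[C@H]1CC[C@@H](CCCC)O1
F6 | step 1 | bis(trimethylsilyl) (2S)-2-[(trimethylsilyl)oxy]butanedioate | C[Si](C)(C)O[C@@H](CC(=O)O[Si](C)(C)C)C(=O)O[Si](C)(C)C
F7 | step 1 | trimethylsilyl 2-[(2S,4S)-2-butyl-5-oxo-1,3-dioxolan-4-yl]acetate | C[Si](C)(C)OC(=O)C[C@H]1C(=O)O[C@@H](CCCC)O1
F8 | step 11 | 2-[(2R,5R)-5-butyloxolan-2-yl]acetic acid | OC(=O)C[C@H]1CC[C@@H](CCCC)O1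
F9 | step 11 | 2-[(2R,5R)-5-butyloxolan-2-yl]-N-methoxy-N-methylacetamide | CON(C)C(=O)C[C@H]1CC[C@@H](CCCC)O1
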